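## Structural features

The target is a 1-tetralone: aromatic ring A is fused to carbocyclic ring B, which carries the C1 ketone and the C3 secondary carbinol. A 4-hydroxy-2-pyrone (ring C) is bonded through its C6 to C5 of ring A. Ring A is substituted at five of its six positions (C4a, C5 pyronyl, C6 3-methylbutyl, C8 OH, C8a), so the aryl–pyrone bond at C5 is flanked on both sides, by the C4 methylene and by the side chain. C3 (R) is the only stereocentre; it has no neighbouring stereocentre to relay from and lies β to the C1 ketone. The β-hydroxy ketone of ring B is the fragile part: loss of water (or of an alcohol from a C3 ether) under base, acid or heat gives an enone that tautomerises irreversibly to a naphthol, and retro-aldol opening of C2–C3 would racemise C3. The pyrone is an acidic vinylogous acid that is opened by hydroxide and is nucleophilic at its C3, and the C8 phenol is hydrogen-bonded to the peri ketone. The real difficulty is to set a lone carbinol centre in a ring that wants to aromatise, and to attach ring C at the hindered C5 without base. The key step uses the fact that C1–C2–C3(O)–C4 maps onto a 3-oxygenated cyclobutanone whose carbonyl carbon is bonded to C8a: in the derived 1-arylcyclobutanol, C3 lies on a mirror plane, the two C1–CH2 bonds are enantiotopic, and cleaving one while bonding the freed CH2 to C4a makes ring B and renders C3 stereogenic.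

## Logic of the disconnections

18 to 17. The O–CH3 bond at C8 and the O–CH2Ph bond at C3 are cut. The free phenol, pyrone OH and β-hydroxy ketone together are the most fragile array, so they are unveiled last. The gain is that 17 carries the two sensitive oxygens as ethers through all C–C bond formation. The demand is an ether cleavage at low temperature, without base, that neither ionises the C3–O bond nor dehydrates ring B.

17 to 16. The O1–C6 bond of ring C is cut (and the tert-butyl group restored on the ester oxygen). A C6-metallated 4-alkoxy-2-pyrone is not a catalogue reagent and would need an unproven synthesis of its own, so ring C is built on the arene instead of being cross-coupled. The gain is an acyclic ynone β-keto ester. The demand is a 6-endo oxygen cyclisation at an alkyne carbon that bears a hindered aryl group, under non-basic conditions.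

16 to 15. The side-chain ketone is traced back to a carbinol. A terminal ynone could not survive a coupling, whereas the alkynol 14 can. The gain is a stable coupling partner; the demand is a neutral oxidation that leaves the benzyl ether and ring B alone.

15 to 9 and 14. The C5–C(sp) bond is cut, the only bond joining ring A to the side chain. The gain is convergence. The demand is a coupling at a di-ortho-substituted, electron-rich C–Br bond with a base mild enough for the β-alkoxy ketone.

14 to 13, and 13 to 10 and 11. The C–Si bond is cut, then the bond between the carbinol carbon and the ester α-carbon (aldol). Both fragments are catalogue compounds; the demand is only clean 1,2-addition.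

9 to 8. The C5–Br bond is cut. The handle is installed after ring B is made so that the key step sees a single C–Br bond. The demand is substitution para to the methoxy group (C5) and not ortho (C7) or α to the ketone.

8 to 7 (key disconnection). The C4a–C4 bond is cut, C4 is reconnected to C1, the ketone becomes a carbinol and bromine is placed on C4a. This turns a chiral tetralone into an achiral compound with a mirror plane through C3, so one C–C bond formation delivers ring B and the only stereocentre. The demand is catalyst-controlled choice between two enantiotopic C–C bonds, intramolecular C–C coupling, and no β-elimination at the alkylmetal stage.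

7 to 3 and 4. The C8a–C1 bond (aryl to carbinol carbon) is cut. The gain is an aryl nucleophile and a catalogue ketone. The demand is metalation between bromine and methoxy without loss of metal bromide, addition without enolisation, and attack anti to the benzyloxy group so that a single achiral diastereomer forms.

3 to 1 and 2. The bond between ring A and the first CH2 of the side chain is cut. The carbon–iodine bond of 1 reacts ahead of its C–Br bond, so mono-alkylation is chemoselective and not statistical. The demand is that the C–Br bond is left intact.

## Other disconnections considered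

Alternative 1: Ring A is built onto ring B by cutting C4a–C5 and C8–C8a. In the forward step the dienolate of the glutaconate diester A3 adds through C5 to C4a of the sulfinyl enone A2 (Michael), the resulting enolate carbon C8a attacks the distal ester (Claisen), and sulfoxide elimination with enolisation aromatises ring A to give A1.
- In its favour: every substituent of ring A is placed by construction, with the C5 carbon already present. On this point it is better than the chosen plan, which relies on a regioselective late bromination. It also forms two C–C bonds and an aromatic ring in one operation (better bond economy than the chosen key step), and C3 is bought in as a stereodefined carbinol in A2 and not created by a catalyst.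
- Against it here: the cascade runs in base on a β-silyloxy ketone, and A1 is itself a β-silyloxy tetralone, so loss of silanol with aromatisation of ring B is a standing threat. The α versus γ reactivity of the dienolate and the alkene geometry of A3 must be controlled. A2 needs several steps of its own. The ester of A1, flanked by two ortho groups, must still be turned into the pyrone by acylation chemistry that is either strongly basic or sterically slow.
- Comparison: on structure it is the better plan for ring A and the worse one for ring C. On mechanism it trades one catalyst-controlled step for an anionic cascade on a base-labile ring. On step count it is expected to be equal or longer.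

Alternative 2: Both ring B anchors are cut at once, C4a–C4 and C8a–C1. Fluoride would release the aryne from the silyl triflate A5; the enolate of methyl acetoacetate A6 adds at C4a, the aryl anion at C8a closes onto the acetyl carbonyl, and fragmentation of the four-membered alkoxide gives A4.
- In its favour: the regiochemistry is dictated by the methoxy group next to the aryne, a reliable effect. The step is metal-free and mild, forms two C–C bonds in one operation (better than the chosen key step on bond count), and avoids an ortho-bromo aryllithium.
- Against it here: it closes no ring and sets no stereocentre. Direct Claisen closure of A4 would give a 1,3-dione that aromatises, so the ester must be reduced to the aldehyde and ring B closed by an enantioselective aldol, which is the problem of Alternative 3. A5 needs three to four steps. C5 is still unfunctionalised afterwards, which is equal to the chosen plan.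
- Comparison: equal on the C5 problem, better on the regiocontrol of the two anchors, worse on stereocontrol (deferred to a later, less certain step), and probably longer.

Alternative 3: The C2–C3 bond is cut. A dinuclear zinc catalyst of the ProPhenol type would enolise the C8a acetyl group of the keto aldehyde A8 and add C2 to the aldehyde carbon, closing ring B (6-enolexo-exo-trig) and setting C3 in A7.
- In its favour: the stereocentre is made in the last C–C bond-forming event as a free carbinol, so no C3 protecting group and no organometallic with a β-oxygen are involved. Ring C is already in place, so only two O-deprotections remain; on end-game economy it is better than the chosen plan. Catalytic direct aldol reactions of aryl methyl ketones are an established reaction type, so on precedent for the enantioselective event it is at least equal.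
- Against it here: A8 is an arylacetaldehyde whose benzylic CH2 is more acidic than the twisted, di-ortho-substituted acetyl group, so enolisation on the wrong side and self-condensation compete. Under zinc alkoxide A7 can undergo retro-aldol (loss of ee) or dehydration and aromatisation. The pyrone can bind zinc. A8, a hexasubstituted benzene, needs a long synthesis of its own.
- Comparison: the chosen plan is better on the robustness of its precursor (a stable, achiral carbinol) and in fixing C3 as an ether that cannot retro-aldolise. Alternative 3 is better on the number of steps after ring closure.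

Key step: step 3

Assumption: 1, 2, 4, 10 and 11 are taken as catalogue compounds.
Assumption: the sense of induction of the ferrocenyl aminophosphine in step 3 cannot be assigned in advance; the ligand antipode that delivers (R)-8 is the one used (both antipodes are available).
Remark: the structures of the key-step precursor 7 (OH cis to benzyloxy, mirror plane) and product 8 (R at C3, as in the target) were checked and needed no correction; the changes to the design lie outside the key step (chemoselective mono-alkylation of a bromo-iodo arene, and ring C built in place rather than coupled as a stannane).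

Step 1
Reactants: 1 1-bromo-3-iodo-5-methoxybenzene; 2 (3-methylbutyl)zinc bromide (0.5 M in THF)
Product: 3 1-bromo-3-methoxy-5-(3-methylbutyl)benzene
Conditions: Pd(dppf)Cl2 (2 mol%), THF, 0 °C to rt
Reagents that add atoms: none
Why: Negishi coupling; zerovalent palladium inserts far faster into the carbon–iodine bond than into C–Br, so mono-alkylation is chemoselective, and the wide-bite-angle dppf ligand favours reductive elimination over β-hydride loss from the primary alkyl group.

Step 2
Reactants: 3 1-bromo-3-methoxy-5-(3-methylbutyl)benzene; 4 3-(benzyloxy)cyclobutan-1-one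
Product: 7 cis-3-(benzyloxy)-1-[2-bromo-6-methoxy-4-(3-methylbutyl)phenyl]cyclobutan-1-ol, via aryllithium 5 (not isolated), via arylcerium dichloride 6 (not isolated)
Conditions: LiN(i-Pr)2 (1.1 equiv), THF, −78 °C, 1 h; CeCl3 (1.3 equiv), −78 °C; then 4, −78 to −40 °C; aq. NH4Cl
Reagents that add atoms: none
Why: Directed ortho-lithiation removes the most acidic ring proton, flanked by Br and OMe, and the doubly ortho-substituted aryllithium is kept at −78 °C where loss of LiBr is slow; transmetalation to the organocerium gives clean 1,2-addition to the enolisable cyclobutanone, and the nucleophile enters the puckered ring anti to the 3-benzyloxy group, so OH ends cis to OBn and the product is a single achiral diastereomer.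

Step 3
Reactants: 7 cis-3-(benzyloxy)-1-[2-bromo-6-methoxy-4-(3-methylbutyl)phenyl]cyclobutan-1-ol
Product: 8 (3R)-3-(benzyloxy)-8-methoxy-6-(3-methylbutyl)-3,4-dihydronaphthalen-1(2H)-one
Conditions: Pd(OAc)2 (5 mol%), N,N-dimethyl-1-[2-(diphenylphosphino)ferrocenyl]ethylamine (10 mol%; usual PPFA diastereomer, the antipode that furnishes (R)-8), Cs2CO3 (2 equiv), toluene (0.02 M), 60 °C
Reagents that add atoms: none
Why: Zerovalent palladium formed from Pd(OAc)2 and the aminophosphine inserts into the only C–Br bond (C4a), Cs2CO3 turns the tertiary alcohol into a palladium-bound alkoxide, β-carbon elimination cleaves one of the two enantiotopic C1–CH2 bonds of the strained ring (about 26 kcal/mol released) so that the carbinol carbon becomes the C1 ketone and the freed CH2 a primary alkylpalladium, and C(sp2)–C(sp3) reductive elimination joins this CH2 (C4) to C4a. The closest known reaction types are the bimolecular palladium-catalysed ring-opening arylation of tert-cyclobutanols with aryl bromides, which desymmetrises 3-substituted cyclobutanols with ferrocenyl aminophosphines, and the ring expansion of 1-(2-haloaryl)cyclobutanols to 1-tetralones under monovalent rhodium catalysis; the step carries the first over to the substrate class of the second. Ring B closes by reductive elimination from a seven-membered aryl(alkyl)palladacycle, a four-to-six ring expansion driven by strain release and not a Baldwin-type closure. C3 becomes a stereocentre only through the choice between the two C1–CH2 bonds; no bond at C3 is touched and the substrate, having a mirror plane, has no bias of its own, so the chiral N,P ligand on palladium is the sole control element and the choice of antipode fixes R. The step needs reductive elimination to outrun β-hydride and β-benzyloxy elimination from the alkylpalladium; the cis-chelating ligand leaves no free site and the cyclic aryl(alkyl)palladium cannot easily place C3–H or C3–O syn to the metal. It also needs the alkoxide-bound palladium to reach a ring CH2 although aryl group and alkoxide sit on one molecule; the hemilabile amine arm, the high dilution (against alkoxide transfer between molecules) and the ring strain are what the design relies on, and this point is taken up under the uncertain steps.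

Step 4
Reactants: 8 (3R)-3-(benzyloxy)-8-methoxy-6-(3-methylbutyl)-3,4-dihydronaphthalen-1(2H)-one
Product: 9 (3R)-3-(benzyloxy)-5-bromo-8-methoxy-6-(3-methylbutyl)-3,4-dihydronaphthalen-1(2H)-one
Conditions: NBS (1.05 equiv), MeCN, 0 °C to rt, dark
Reagents that add atoms: N-bromosuccinimide, O=C1CCC(=O)N1Br
Why: Electrophilic aromatic bromination; C5 is para to the methoxy group, ortho to two alkyl groups and meta to the acyl group, whereas C7 is shielded by the methoxy methyl group that is turned away from the peri carbonyl, and polar NBS in MeCN without acid favours ring over α-keto or benzylic bromination; C3 is not touched.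

Step 5
Reactants: 10 tert-butyl acetate; 11 3-(trimethylsilyl)prop-2-ynal
Product: 13 tert-butyl 3-hydroxy-5-(trimethylsilyl)pent-4-ynoate (racemic), via lithium enolate 12 (not isolated)
Conditions: LiN(i-Pr)2 (1.05 equiv), THF, −78 °C; then 11, −78 °C; aq. NH4Cl
Reagents that add atoms: none
Why: Aldol addition of an ester lithium enolate to a non-enolisable ynal, 1,2-selective at −78 °C; the carbinol is oxidised later, so its configuration does not matter.

Step 6
Reactants: 13 tert-butyl 3-hydroxy-5-(trimethylsilyl)pent-4-ynoate
Product: 14 tert-butyl 3-hydroxypent-4-ynoate (racemic)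
Conditions: K2CO3 (0.2 equiv), MeOH, 0 °C
Reagents that add atoms: none
Why: Methanolysis of the alkynyl C–Si bond; the tert-butyl ester does not transesterify at 0 °C and the short, cold exposure avoids retro-aldol cleavage.

Step 7
Reactants: 9 (3R)-3-(benzyloxy)-5-bromo-8-methoxy-6-(3-methylbutyl)-3,4-dihydronaphthalen-1(2H)-one; 14 tert-butyl 3-hydroxypent-4-ynoate
Product: 15 tert-butyl 5-[(7R)-7-(benzyloxy)-4-methoxy-2-(3-methylbutyl)-5-oxo-5,6,7,8-tetrahydronaphthalen-1-yl]-3-hydroxypent-4-ynoate (both epimers at the side-chain carbinol)
Conditions: Pd(PhCN)2Cl2 (5 mol%), [HP(t-Bu)3]BF4 (10 mol%), CuI (5 mol%), i-Pr2NH, dioxane, rt to 45 °C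
Reagents that add atoms: none
Why: Sonogashira coupling; the bulky, electron-rich P(t-Bu)3 allows oxidative addition at the di-ortho-substituted, electron-rich C–Br bond near room temperature, and a secondary amine at that temperature is too weak a base to expel benzyl alcohol from the β-alkoxy ketone; the epimer mixture converges in step 8.

Step 8
Reactants: 15 tert-butyl 5-[(7R)-7-(benzyloxy)-4-methoxy-2-(3-methylbutyl)-5-oxo-5,6,7,8-tetrahydronaphthalen-1-yl]-3-hydroxypent-4-ynoate
Product: 16 tert-butyl 5-[(7R)-7-(benzyloxy)-4-methoxy-2-(3-methylbutyl)-5-oxo-5,6,7,8-tetrahydronaphthalen-1-yl]-3-oxopent-4-ynoate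
Conditions: Dess–Martin periodinane (1.3 equiv), NaHCO3, CH2Cl2, 0 °C
Reagents that add atoms: none
Why: Dess–Martin oxidation of the secondary propargylic alcohol to the ynone under buffered, neutral conditions that touch neither the benzyl ether nor ring B; both epimers give the same ynone, which is used without storage.

Step 9
Reactants: 16 tert-butyl 5-[(7R)-7-(benzyloxy)-4-methoxy-2-(3-methylbutyl)-5-oxo-5,6,7,8-tetrahydronaphthalen-1-yl]-3-oxopent-4-ynoate
Product: 17 (3R)-3-(benzyloxy)-5-(4-hydroxy-2-oxo-2H-pyran-6-yl)-8-methoxy-6-(3-methylbutyl)-3,4-dihydronaphthalen-1(2H)-one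
Conditions: (SPhos)AuNTf2 (5 mol%; SPhos = 2-dicyclohexylphosphino-2',6'-dimethoxybiphenyl), MeNO2/AcOH 4:1, rt
Reagents that add atoms: none
Why: Gold-catalysed 6-endo-dig oxycyclisation of a tert-butyl 3-oxoalk-4-ynoate; monovalent gold activates the alkyne, the ester carbonyl oxygen attacks the ynone β-carbon (the aryl-bearing one, as the ynone polarisation dictates), the tert-butyl group leaves as isobutene and protodeauration gives the 4-hydroxy-2-pyrone; the weakly acidic medium spares the β-alkoxy ketone.

Step 10
Reactants: 17 (3R)-3-(benzyloxy)-5-(4-hydroxy-2-oxo-2H-pyran-6-yl)-8-methoxy-6-(3-methylbutyl)-3,4-dihydronaphthalen-1(2H)-one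
Product: 18 (3R)-3,8-dihydroxy-5-(4-hydroxy-2-oxo-2H-pyran-6-yl)-6-(3-methylbutyl)-3,4-dihydronaphthalen-1(2H)-one (target, CNP0134824.1)
Conditions: BCl3 (6 equiv), C6HMe5 (4 equiv), CH2Cl2, −78 to −20 °C; MeOH, pH 5 phosphate buffer
Reagents that add atoms: none
Why: Lewis-acid ether cleavage; BCl3 chelated between the C1 carbonyl and the peri methoxy oxygen cleaves the methyl ether, and the secondary benzyl ether is cleaved at the benzylic carbon with pentamethylbenzene trapping the benzyl cation so that the pyrone is not C-benzylated; the C3–O bond is never broken, so R is retained, and the cold, base-free conditions avoid dehydration of ring B.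

## Compound list

1 | 1-bromo-3-iodo-5-methoxybenzene | COc1cc(Br)cc(I)c1 | starting material
2 | (3-methylbutyl)zinc bromide | CC(C)CC[Zn]Br | starting material
3 | 1-bromo-3-methoxy-5-(3-methylbutyl)benzene | COc1cc(Br)cc(CCC(C)C)c1 | intermediate
4 | 3-(benzyloxy)cyclobutan-1-one | O=C1CC(OCc2ccccc2)C1 | starting material
5 | [2-bromo-6-methoxy-4-(3-methylbutyl)phenyl]lithium | [Li]c1c(Br)cc(CCC(C)C)cc1OC | intermediate
6 | [2-bromo-6-methoxy-4-(3-methylbutyl)phenyl]cerium dichloride | Cl[Ce](Cl)c1c(Br)cc(CCC(C)C)cc1OC | intermediate
7 | cis-3-(benzyloxy)-1-[2-bromo-6-methoxy-4-(3-methylbutyl)phenyl]cyclobutan-1-ol (achiral) | CC(C)CCc1cc(OC)c(c(Br)c1)[C@]1(O)C[C@@H](OCc2ccccc2)C1 | intermediate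
8 | (3R)-3-(benzyloxy)-8-methoxy-6-(3-methylbutyl)-3,4-dihydronaphthalen-1(2H)-one | CC(C)CCc1cc(OC)c2c(c1)C[C@@H](OCc1ccccc1)CC2=O | intermediate
9 | (3R)-3-(benzyloxy)-5-bromo-8-methoxy-6-(3-methylbutyl)-3,4-dihydronaphthalen-1(2H)-one | CC(C)CCc1cc(OC)c2c(c1Br)C[C@@H](OCc1ccccc1)CC2=O | intermediate
10 | tert-butyl acetate | CC(=O)OC(C)(C)C | starting material
11 | 3-(trimethylsilyl)prop-2-ynal | O=CC#C[Si](C)(C)C | starting material
12 | lithium enolate of tert-butyl acetate | [Li]OC(=C)OC(C)(C)C | intermediate
13 | tert-butyl 3-hydroxy-5-(trimethylsilyl)pent-4-ynoate (racemic) | CC(C)(C)OC(=O)CC(O)C#C[Si](C)(C)C | intermediate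
14 | tert-butyl 3-hydroxypent-4-ynoate (racemic) | CC(C)(C)OC(=O)CC(O)C#C | intermediate
15 | tert-butyl 5-[(7R)-7-(benzyloxy)-4-methoxy-2-(3-methylbutyl)-5-oxo-5,6,7,8-tetrahydronaphthalen-1-yl]-3-hydroxypent-4-ynoate (both side-chain epimers) | CC(C)CCc1cc(OC)c2c(c1C#CC(O)CC(=O)OC(C)(C)C)C[C@@H](OCc1ccccc1)CC2=O | intermediate
16 | tert-butyl 5-[(7R)-7-(benzyloxy)-4-methoxy-2-(3-methylbutyl)-5-oxo-5,6,7,8-tetrahydronaphthalen-1-yl]-3-oxopent-4-ynoate | CC(C)CCc1cc(OC)c2c(c1C#CC(=O)CC(=O)OC(C)(C)C)C[C@@H](OCc1ccccc1)CC2=O | intermediate
17 | (3R)-3-(benzyloxy)-5-(4-hydroxy-2-oxo-2H-pyran-6-yl)-8-methoxy-6-(3-methylbutyl)-3,4-dihydronaphthalen-1(2H)-one | CC(C)CCc1cc(OC)c2c(c1-c1cc(O)cc(=O)o1)C[C@@H](OCc1ccccc1)CC2=O | intermediate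
18 | (3R)-3,8-dihydroxy-5-(4-hydroxy-2-oxo-2H-pyran-6-yl)-6-(3-methylbutyl)-3,4-dihydronaphthalen-1(2H)-one | CC(C)CCc1cc(O)c2c(c1-c1cc(O)cc(=O)o1)C[C@@H](O)CC2=O | target

## Step count and uncertain steps

Total step count: 10 (steps 1 to 10). Longest linear sequence: 8 steps (1, 2, 3, 4, 7, 8, 9, 10); steps 5 and 6 make the side-chain fragment.

Step 3 (key step). After oxidative addition the aryl group and the alkoxide sit on the same palladium and tend to close a flat five-membered C,O-chelate. In that chelate both ring CH2 groups point away from the metal, so the syn arrangement Pd–O–C1–CH2 needed for β-carbon elimination is hard to reach. The likely failure processes are: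
- stalling of the chelate, followed by protodebromination;
- C–C cleavage at the palladium of a second molecule, which leads to intermolecular arylation and chain growth instead of ring B;
- loss of benzyl alkoxide or of a β-hydride from the alkylpalladium, which opens the chain for good;
- base-promoted loss of benzyl alcohol from the product at 60 °C, with aromatisation;
- poor discrimination of the enantiotopic bonds.

Fallback, from 3 to 9, by a chiral-pool route that needs no C–C cleavage. 3 is converted (Mg, LiCl, THF) into [3-methoxy-5-(3-methylbutyl)phenyl]magnesium bromide F1, which opens ethyl (S)-oxiran-2-ylacetate at its terminal carbon under CuI catalysis at −30 °C to give ethyl (3R)-3-hydroxy-4-[3-methoxy-5-(3-methylbutyl)phenyl]butanoate F2. Neutral O-benzylation (2-benzyloxy-1-methylpyridinium triflate, MgO, PhCF3) gives ethyl (3R)-3-(benzyloxy)-4-[3-methoxy-5-(3-methylbutyl)phenyl]butanoate F3. NBS in MeCN brominates para to the methoxy group, between the two alkyl groups, to give ethyl (3R)-3-(benzyloxy)-4-[2-bromo-5-methoxy-3-(3-methylbutyl)phenyl]butanoate F4; this bromine is the later C5 handle and also blocks the wrong site of ring closure. LiOH in aqueous THF at 0 °C gives (3R)-3-(benzyloxy)-4-[2-bromo-5-methoxy-3-(3-methylbutyl)phenyl]butanoic acid F5. 1-Chloro-N,N,2-trimethylprop-1-en-1-amine gives (3R)-3-(benzyloxy)-4-[2-bromo-5-methoxy-3-(3-methylbutyl)phenyl]butanoyl chloride F6, and SnCl4 at −78 °C closes ring B by Friedel–Crafts acylation at the only free position ortho to the side chain (ortho to methoxy), which gives 9. The stereocentre comes from the epoxide and no bond to it is broken.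

Step 2. The ortho-bromo aryllithium can lose LiBr to an aryne or let the halogen migrate while it waits for transmetalation and addition. Proton transfer from the cyclobutanone would return 3. Incomplete anti addition would give some trans isomer, a different substrate for step 3.

Fallback, from 3 to 7, separating the short-lived lithium species from the slow addition. 3 is lithiated as before and quenched at once with I2 at −78 °C to give 1-bromo-2-iodo-3-methoxy-5-(3-methylbutyl)benzene F7. Iodine–magnesium exchange with i-PrMgCl·LiCl at −40 °C gives the thermally stable [2-bromo-6-methoxy-4-(3-methylbutyl)phenyl]magnesium chloride F8, which adds to 4 in the presence of LaCl3·2LiCl at 0 °C to give 7.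

Step 7. Oxidative addition at the di-ortho-substituted, electron-rich C–Br bond may be slow. Oxidative dimerisation of the alkyne would then take over, and warming with amine would expel benzyl alcohol from ring B with aromatisation.

Fallback, from 14 and 9 to 15, by a base-free Stille alkynylation. 14 is silylated (t-BuMe2SiCl, imidazole) to tert-butyl 3-[(tert-butyldimethylsilyl)oxy]pent-4-ynoate F9. Heating with Bu3SnOMe at 60 °C gives tert-butyl 3-[(tert-butyldimethylsilyl)oxy]-5-(tributylstannyl)pent-4-ynoate F10. This couples with 9 (Pd2(dba)3, P(t-Bu)3, toluene, 80 °C) to give tert-butyl 5-[(7R)-7-(benzyloxy)-4-methoxy-2-(3-methylbutyl)-5-oxo-5,6,7,8-tetrahydronaphthalen-1-yl]-3-[(tert-butyldimethylsilyl)oxy]pent-4-ynoate F11, and HF·pyridine removes the silyl group to give 15.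

Step 9. Attack of the ester oxygen at the alkyne carbon that bears the bulky aryl group may be slowed. Then 5-exo closure, hydration of the ynone, or loss of the tert-butyl group followed by decarboxylation of the β-keto acid could compete.

Fallback, from 16 to 17, without gold. Pyrrolidine adds to the ynone at 0 °C to give tert-butyl 5-[(7R)-7-(benzyloxy)-4-methoxy-2-(3-methylbutyl)-5-oxo-5,6,7,8-tetrahydronaphthalen-1-yl]-3-oxo-5-(pyrrolidin-1-yl)pent-4-enoate F12. Aqueous AcOH hydrolyses it to tert-butyl 5-[(7R)-7-(benzyloxy)-4-methoxy-2-(3-methylbutyl)-5-oxo-5,6,7,8-tetrahydronaphthalen-1-yl]-3,5-dioxopentanoate F13. Heating in toluene at 110 °C generates the acylketene, which is trapped by the enol oxygen to give 17.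

Step 10. Lewis-acid-promoted loss of the C3 oxygen substituent, followed by tautomerisation, would aromatise ring B. Cleavage of the secondary benzyl ether may be incomplete, and the benzyl cation may alkylate the pyrone.

Fallback, from 17 to 18, in two stages. Hydrogenolysis (H2, Pd(OH)2/C, EtOAc, short contact) removes the benzyl group to give (3R)-3-hydroxy-5-(4-hydroxy-2-oxo-2H-pyran-6-yl)-8-methoxy-6-(3-methylbutyl)-3,4-dihydronaphthalen-1(2H)-one F14. Then BCl3 (2 equiv, −78 °C) cleaves only the chelated peri methyl ether to give 18, so no benzyl cation is formed next to the carbinol.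

## Further compounds

F1 | step 3 | [3-methoxy-5-(3-methylbutyl)phenyl]magnesium bromide | COc1cc([Mg]Br)cc(CCC(C)C)c1
F2 | step 3 | ethyl (3R)-3-hydroxy-4-[3-methoxy-5-(3-methylbutyl)phenyl]butanoate | CCOC(=O)C[C@H](O)Cc1cc(OC)cc(CCC(C)C)c1
F3 | step 3 | ethyl (3R)-3-(benzyloxy)-4-[3-methoxy-5-(3-methylbutyl)phenyl]butanoate | CCOC(=O)C[C@H](OCc1ccccc1)Cc1cc(OC)cc(CCC(C)C)c1
F4 | step 3 | ethyl (3R)-3-(benzyloxy)-4-[2-bromo-5-methoxy-3-(3-methylbutyl)phenyl]butanoate | CCOC(=O)C[C@H](OCc1ccccc1)Cc1cc(OC)cc(CCC(C)C)c1Br
F5 | step 3 | (3R)-3-(benzyloxy)-4-[2-bromo-5-methoxy-3-(3-methylbutyl)phenyl]butanoic acid | OC(=O)C[C@H](OCc1ccccc1)Cc1cc(OC)cc(CCC(C)C)c1Br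
F6 | step 3 | (3R)-3-(benzyloxy)-4-[2-bromo-5-methoxy-3-(3-methylbutyl)phenyl]butanoyl chloride | ClC(=O)C[C@H](OCc1ccccc1)Cc1cc(OC)cc(CCC(C)C)c1Br
F7 | step 2 | 1-bromo-2-iodo-3-methoxy-5-(3-methylbutyl)benzene | COc1cc(CCC(C)C)cc(Br)c1I
F8 | step 2 | [2-bromo-6-methoxy-4-(3-methylbutyl)phenyl]magnesium chloride | COc1cc(CCC(C)C)cc(Br)c1[Mg]Cl
F9 | step 7 | tert-butyl 3-[(tert-butyldimethylsilyl)oxy]pent-4-ynoate | CC(C)(C)OC(=O)CC(O[Si](C)(C)C(C)(C)C)C#C
F10 | step 7 | tert-butyl 3-[(tert-butyldimethylsilyl)oxy]-5-(tributylstannyl)pent-4-ynoate | CC(C)(C)OC(=O)CC(O[Si](C)(C)C(C)(C)C)C#C[Sn](CCCC)(CCCC)CCCC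
F11 | step 7 | tert-butyl 5-[(7R)-7-(benzyloxy)-4-methoxy-2-(3-methylbutyl)-5-oxo-5,6,7,8-tetrahydronaphthalen-1-yl]-3-[(tert-butyldimethylsilyl)oxy]pent-4-ynoate | CC(C)CCc1cc(OC)c2c(c1C#CC(O[Si](C)(C)C(C)(C)C)CC(=O)OC(C)(C)C)C[C@@H](OCc1ccccc1)CC2=O
F12 | step 9 | tert-butyl 5-[(7R)-7-(benzyloxy)-4-methoxy-2-(3-methylbutyl)-5-oxo-5,6,7,8-tetrahydronaphthalen-1-yl]-3-oxo-5-(pyrrolidin-1-yl)pent-4-enoate | CC(C)CCc1cc(OC)c2c(c1C(=CC(=O)CC(=O)OC(C)(C)C)N1CCCC1)C[C@@H](OCc1ccccc1)CC2=O
F13 | step 9 | tert-butyl 5-[(7R)-7-(benzyloxy)-4-methoxy-2-(3-methylbutyl)-5-oxo-5,6,7,8-tetrahydronaphthalen-1-yl]-3,5-dioxopentanoate | CC(C)CCc1cc(OC)c2c(c1C(=O)CC(=O)CC(=O)OC(C)(C)C)C[C@@H](OCc1ccccc1)CC2=O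
F14 | step 10 | (3R)-3-hydroxy-5-(4-hydroxy-2-oxo-2H-pyran-6-yl)-8-methoxy-6-(3-methylbutyl)-3,4-dihydronaphthalen-1(2H)-one | CC(C)CCc1cc(OC)c2c(c1-c1cc(O)cc(=O)o1)C[C@@H](O)CC2=O
A1 | alternative 1 | prop-2-en-1-yl (7R)-7-[(tert-butyldimethylsilyl)oxy]-4-hydroxy-2-(3-methylbutyl)-5-oxo-5,6,7,8-tetrahydronaphthalene-1-carboxylate | CC(C)CCc1cc(O)c2c(c1C(=O)OCC=C)C[C@@H](O[Si](C)(C)C(C)(C)C)CC2=O
A2 | alternative 1 | (5R)-5-[(tert-butyldimethylsilyl)oxy]-2-(4-methylbenzenesulfinyl)cyclohex-2-en-1-one (either configuration at sulfur) | Cc1ccc(cc1)S(=O)C1=CC[C@@H](O[Si](C)(C)C(C)(C)C)CC1=O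
A3 | alternative 1 | 1-methyl 5-prop-2-en-1-yl 3-(3-methylbutyl)pent-2-enedioate | C=CCOC(=O)CC(CCC(C)C)=CC(=O)OC
A4 | alternative 2 | methyl 2-[2-acetyl-3-methoxy-5-(3-methylbutyl)phenyl]acetate | COC(=O)Cc1cc(CCC(C)C)cc(OC)c1C(C)=O
A5 | alternative 2 | 3-methoxy-5-(3-methylbutyl)-2-(trimethylsilyl)phenyl trifluoromethanesulfonate | COc1cc(CCC(C)C)cc(OS(=O)(=O)C(F)(F)F)c1[Si](C)(C)C
A6 | alternative 2 | methyl acetoacetate | COC(=O)CC(C)=O
A7 | alternative 3 | (3R)-5-[4-(benzyloxy)-2-oxo-2H-pyran-6-yl]-3-hydroxy-8-methoxy-6-(3-methylbutyl)-3,4-dihydronaphthalen-1(2H)-one | CC(C)CCc1cc(OC)c2c(c1-c1cc(OCc3ccccc3)cc(=O)o1)C[C@@H](O)CC2=O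
A8 | alternative 3 | {2-acetyl-6-[4-(benzyloxy)-2-oxo-2H-pyran-6-yl]-3-methoxy-5-(3-methylbutyl)phenyl}acetaldehyde | CC(C)CCc1cc(OC)c(C(C)=O)c(CC=O)c1-c1cc(OCc2ccccc2)cc(=O)o1
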